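**Retrosynthetic overview**

1. Rings: the benzene ring is bought as a nitro-dimethoxybenzaldehyde (nitro = latent C20 amine). The only ring formed is the 19-membered lactam, closed last at N–C1 by attack of the free aryl amine on a C1 thioester, as in the amide-synthase chain release. Only the unmasking of the hydroquinone follows.
2. Seco thioester ⇒ C3–C4 Suzuki coupling of a (Z)-alkenylboronate (C4–C21) with S-ethyl (E)-3-iodo-2-methylprop-2-enethioate (C1–C3).
3. C4–C7 ⇒ syn-selective SE2′ propargylation of a C7 enal with an allenylstannane, then carbamoylation and trans-hydroboration. C7–C8 ⇒ cross-metathesis with methacrolein.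
4. C9–C11 and C12–C15 ⇒ two phosphoric-acid-catalysed (Z)-crotylborations (10,11-syn and 14,15-syn). C11 ⇒ hydroformylation. C12–O ⇒ enamine α-oxyamination with TEMPO; the O–N ether masks 12-OH until the nitro reduction.

Assumption: atoms are numbered C1 (amide carbonyl) to C15 (benzylic carbon), arene C16–C21 with N on C20. The SMILES then reads 2E,4Z,8E and 6S,7R,10S,11R,12S,14S,15R. Compounds 1, 4, 18 and (R)-TRIP are taken as catalogue items.

**Route**

Step 1
Reactants: 1 2-hydroxy-5-methoxy-3-nitrobenzaldehyde; 2 iodomethane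
Product: 3 2,5-dimethoxy-3-nitrobenzaldehyde
Conditions: MeI, K2CO3, DMF, 40 °C
Reagents that add atoms: iodomethane, CI
Why: Williamson O-methylation of the acidic ortho-nitrophenol; no stereocentre is involved.

Step 2
Reactants: 3 2,5-dimethoxy-3-nitrobenzaldehyde; 4 (Z)-crotylboronic acid pinacol ester
Product: 6 (1R,2S)-1-(2,5-dimethoxy-3-nitrophenyl)-2-methylbut-3-en-1-ol, via pinacol borate ester 5 (not isolated)
Conditions: (R)-TRIP phosphoric acid (5 mol%), toluene, −30 °C; aqueous work-up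
Reagents that add atoms: (Z)-crotylboronic acid pinacol ester, C/C=C\CB1OC(C)(C)C(C)(C)O1
Why: Chiral phosphoric-acid-catalysed crotylboration through a closed chair transition state; the Z-crotyl geometry gives the 14,15-syn pair and the (R)-acid directs attack to the Re face of the aldehyde, setting 15R and 14S.

Step 3
Reactants: 6 homoallylic alcohol; 2 iodomethane
Product: 7 2,5-dimethoxy-1-[(1R,2S)-1-methoxy-2-methylbut-3-en-1-yl]-3-nitrobenzene
Conditions: NaH, MeI, THF, 0 → 23 °C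
Reagents that add atoms: iodomethane, CI
Why: Williamson etherification of the benzylic alkoxide (C15-OMe); the stereocentres are not touched.

Step 4
Reactants: 7 methyl ether; 8 carbon monoxide
Product: 9 (4S,5R)-5-(2,5-dimethoxy-3-nitrophenyl)-5-methoxy-4-methylpentanal
Conditions: Rh(acac)(CO)2 (1 mol%), Xantphos (2 mol%), CO/H2 (1:1, 10 bar), toluene, 70 °C
Reagents that add atoms: carbon monoxide, [C-]#[O+]
Why: Linear-selective rhodium-catalysed hydroformylation of the terminal alkene (wide-bite-angle diphosphine, reinforced by allylic branching) adds C11 as the aldehyde; no stereocentre is touched.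

Step 5
Reactants: 9 aldehyde; 10 TEMPO
Product: 11 (2S,4S,5R)-5-(2,5-dimethoxy-3-nitrophenyl)-5-methoxy-4-methyl-2-[(2,2,6,6-tetramethylpiperidin-1-yl)oxy]pentanal
Conditions: TEMPO, (5S)-5-benzyl-2,2,3-trimethylimidazolidin-4-one trifluoroacetate (20 mol%), CuCl2·2H2O (10 mol%), air, acetone, −20 °C
Reagents that add atoms: TEMPO, CC1(C)CCCC(C)(C)N1[O]
Why: Enamine-catalysed asymmetric α-oxyamination; the 5S-benzyl group shields the Re face of the E-enamine, so oxygen is delivered to the Si face and sets 12S under catalyst control, and the O–N ether then serves as the latent 12-OH.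

Step 6
Reactants: 11 α-oxyaminated aldehyde; 4 (Z)-crotylboronic acid pinacol ester
Product: 13 (3S,4R,5S,7S,8R)-8-(2,5-dimethoxy-3-nitrophenyl)-8-methoxy-3,7-dimethyl-5-[(2,2,6,6-tetramethylpiperidin-1-yl)oxy]oct-1-en-4-ol, via pinacol borate ester 12 (not isolated)
Conditions: (R)-TRIP phosphoric acid (10 mol%), toluene, −30 → 0 °C; aqueous work-up
Reagents that add atoms: (Z)-crotylboronic acid pinacol ester, C/C=C\CB1OC(C)(C)C(C)(C)O1
Why: Second phosphoric-acid-catalysed crotylboration; the chair transition state of the Z-reagent gives 10,11-syn (10S), and Re-face attack directed by the (R)-acid coincides with the polar Felkin–Anh preference of the α-oxygenated aldehyde, giving 11R (11,12-anti) in a matched case.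

Step 7
Reactants: 13 alcohol; 14 trimethyloxonium tetrafluoroborate
Product: 15 1-{[(3S,4R,5S,7S,8R)-8-(2,5-dimethoxy-3-nitrophenyl)-4,8-dimethoxy-3,7-dimethyloct-1-en-5-yl]oxy}-2,2,6,6-tetramethylpiperidine
Conditions: Me3OBF4, 1,8-bis(dimethylamino)naphthalene, CH2Cl2, 23 °C
Reagents that add atoms: trimethyloxonium tetrafluoroborate, C[O+](C)C.F[B-](F)(F)F
Why: Non-basic O-methylation of the hindered secondary alcohol with Meerwein salt (C11-OMe); no stereocentre is touched.

Step 8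
Reactants: 15 terminal alkene; 16 methacrolein
Product: 17 (2E,4S,5R,6S,8S,9R)-9-(2,5-dimethoxy-3-nitrophenyl)-5,9-dimethoxy-2,4,8-trimethyl-6-[(2,2,6,6-tetramethylpiperidin-1-yl)oxy]non-2-enal
Conditions: methacrolein (15 equiv), second-generation Hoveyda–Grubbs catalyst RuCl2(=CH-C6H4-2-OiPr)(H2IMes) (10 mol%), CH2Cl2, 40 °C
Reagents that add atoms: methacrolein, CC(=C)C=O
Why: Olefin cross-metathesis with excess methacrolein gives the thermodynamically favoured E-trisubstituted enal (C7–C9); the allylic C10 centre is not touched.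

Step 9
Reactants: 18 but-3-yn-2-ol (one enantiomer); 19 methanesulfonyl chloride
Product: 20 but-3-yn-2-yl methanesulfonate
Conditions: MsCl, Et3N, CH2Cl2, −78 → 0 °C
Reagents that add atoms: methanesulfonyl chloride, CS(Cl)(=O)=O
Why: O-sulfonylation of the propargylic alcohol with retention, since only the O–S bond is formed.

Step 10
Reactants: 20 mesylate; 21 tributyltin hydride
Product: 23 tributyl(buta-1,2-dien-1-yl)stannane, via tributylstannyllithium 22 (not isolated)
Conditions: Bu3SnH, LiN(iPr)2, THF, 0 °C; CuBr·SMe2, −78 °C; then 20, −78 °C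
Reagents that add atoms: tributyltin hydride, CCCC[SnH](CCCC)CCCC
Why: Anti-SN2′ displacement of the propargylic mesylate by the stannylcuprate transfers central to axial chirality, so the hand of the mesylate sets that of the allene.

Step 11
Reactants: 17 enal; 23 allenylstannane, used as whichever enantiomer leads to 24
Product: 24 (3S,4R,5E,7S,8R,9S,11S,12R)-12-(2,5-dimethoxy-3-nitrophenyl)-8,12-dimethoxy-3,5,7,11-tetramethyl-9-[(2,2,6,6-tetramethylpiperidin-1-yl)oxy]dodec-5-en-1-yn-4-ol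
Conditions: BF3·OEt2 (2.5 equiv), CH2Cl2, −78 °C; aqueous NaHCO3
Reagents that add atoms: tributyl(buta-1,2-dien-1-yl)stannane, [H]C([Sn](CCCC)(CCCC)CCCC)=C=C([H])C
Why: Marshall propargylation, a BF3-promoted SE2′ addition anti to tin through an open antiperiplanar transition state; it gives the 6,7-syn homopropargylic alcohol, with the chosen allene enantiomer fixing 6S and hence 7R under reagent control.

Step 12
Reactants: 24 homopropargylic alcohol; 25 trichloroacetyl isocyanate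
Product: 27 (3S,4R,5E,7S,8R,9S,11S,12R)-12-(2,5-dimethoxy-3-nitrophenyl)-8,12-dimethoxy-3,5,7,11-tetramethyl-9-[(2,2,6,6-tetramethylpiperidin-1-yl)oxy]dodec-5-en-1-yn-4-yl carbamate, via N-trichloroacetyl carbamate 26 (not isolated)
Conditions: Cl3CC(O)NCO, CH2Cl2, 0 °C; then K2CO3, MeOH, 0 °C
Reagents that add atoms: trichloroacetyl isocyanate, ClC(Cl)(Cl)C(=O)N=C=O
Why: Kočovský carbamoylation: the alcohol adds to the isocyanate and methanolysis removes the trichloroacetyl group, with retention at C7.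

Step 13
Reactants: 27 alkynyl carbamate; 28 pinacolborane
Product: 29 (1Z,3S,4R,5E,7S,8R,9S,11S,12R)-12-(2,5-dimethoxy-3-nitrophenyl)-8,12-dimethoxy-3,5,7,11-tetramethyl-1-(4,4,5,5-tetramethyl-1,3,2-dioxaborolan-2-yl)-9-[(2,2,6,6-tetramethylpiperidin-1-yl)oxy]dodeca-1,5-dien-4-yl carbamate
Conditions: HBpin, [Rh(cod)Cl]2 (1.5 mol%), P(iPr)3 (6 mol%), Et3N, cyclohexane, 23 °C
Reagents that add atoms: pinacolborane, CC1(C)OBOC1(C)C
Why: Miyaura trans-hydroboration of the terminal alkyne through a monovalent rhodium vinylidene gives the anti-Markovnikov (Z)-alkenylboronate, fixing the 4Z geometry.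

Step 14
Reactants: 30 diethyl methylmalonate; 31 triiodomethane
Product: 32 diethyl 2-(diiodomethyl)-2-methylpropanedioate
Conditions: NaH, Et2O, 0 °C; then CHI3, reflux
Reagents that add atoms: triiodomethane, IC(I)I
Why: Alkylation of the malonate anion by iodoform installs the diiodomethyl group.

Step 15
Reactants: 32 diiodomethyl malonate; 33 potassium hydroxide
Product: 34 (2E)-3-iodo-2-methylprop-2-enoic acid
Conditions: KOH, EtOH/H2O, reflux; then aqueous HCl
Reagents that add atoms: potassium hydroxide, [K+].[OH-]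
Why: Saponification followed by decarboxylative anti-elimination of iodide gives the E-configured β-iodoacrylic acid (C1–C3 with the 2E geometry).

Step 16
Reactants: 34 iodoacrylic acid; 35 ethanethiol
Product: 36 S-ethyl (2E)-3-iodo-2-methylprop-2-enethioate
Conditions: EtSH (1.05 equiv), DCC, DMAP (5 mol%), CH2Cl2, 0 °C
Reagents that add atoms: ethanethiol, CCS
Why: Steglich thioesterification at low temperature; the alkene geometry is retained.

Step 17
Reactants: 29 (Z)-alkenylboronate; 36 iodo thioester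
Product: 37 S-ethyl (2E,4Z,6S,7R,8E,10S,11R,12S,14S,15R)-7-(carbamoyloxy)-15-(2,5-dimethoxy-3-nitrophenyl)-11,15-dimethoxy-2,6,8,10,14-pentamethyl-12-[(2,2,6,6-tetramethylpiperidin-1-yl)oxy]pentadeca-2,4,8-trienethioate
Conditions: Pd(dppf)Cl2 (5 mol%), aqueous K3PO4, THF, 23 °C
Reagents that add atoms: S-ethyl (2E)-3-iodo-2-methylprop-2-enethioate, C/C(=C\I)C(=O)SCC
Why: Suzuki–Miyaura sp2–sp2 coupling with retention of both alkene geometries gives the (2E,4Z)-dienoyl thioester; the vinyl C–I bond adds to zerovalent palladium far faster than the thioester C–S bond.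

Step 18
Reactants: 37 nitro thioester
Product: 38 S-ethyl (2E,4Z,6S,7R,8E,10S,11R,12S,14S,15R)-15-(3-amino-2,5-dimethoxyphenyl)-7-(carbamoyloxy)-12-hydroxy-11,15-dimethoxy-2,6,8,10,14-pentamethylpentadeca-2,4,8-trienethioate
Conditions: Zn dust, AcOH/THF/H2O (3:1:1), 50 °C
Reagents that add atoms: none
Why: Dissolving-metal reduction with Zn/AcOH converts the nitro group to the aryl amine and cleaves the alkoxyamine N–O bond, releasing 12-OH with retention in the same operation.

Step 19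
Reactants: 38 amino hydroxy thioester
Product: 40 macrolactam (18,21-di-O-methyl ether of the target), via OAt active ester 39 (not isolated)
Conditions: AgOCOCF3 (3 equiv), HOAt (3 equiv), iPr2NEt (6 equiv), DMF, 0.001 M, 23 → 40 °C
Reagents that add atoms: none
Why: Proposed new method: thiophilic monovalent silver activates the C1 thioester (the counterpart of the carrier-protein thioester handled by the amide synthase), HOAt relays the acyl group as ester 39, and the aryl amine, the most nucleophilic neutral group present (ahead of 12-OH and the carbamate NH2), closes the 19-membered lactam at high dilution without hydroxyl protection; the closest known reaction type is silver-ion-assisted thioester aminolysis and lactamisation of unprotected peptide thioesters (Aimoto and Tam type) together with Masamune thioester macrolactonisation; no stereocentre is formed.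

Step 20
Reactants: 40 macrolactam; 41 water
Product: 43 target hydroquinone CNP0548031.1, via para-quinone 42 (not isolated)
Conditions: (NH4)2Ce(NO3)6 (2.5 equiv), MeCN/H2O (4:1), 0 °C; then aqueous Na2S2O4, EtOAc, 23 °C, under argon
Reagents that add atoms: water, O
Why: Oxidative demethylation of the para-dimethoxyarene by tetravalent cerium gives the para-quinone (its oxygens come from water), and dithionite reduces it in the work-up to the hydroquinone; no stereocentre is touched.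

**Compound list**

1 | 2-hydroxy-5-methoxy-3-nitrobenzaldehyde | COc1cc([N+](=O)[O-])c(O)c(c1)C=O | starting material
2 | iodomethane | CI | starting material
3 | 2,5-dimethoxy-3-nitrobenzaldehyde | COc1cc([N+](=O)[O-])c(OC)c(c1)C=O | intermediate
4 | 2-[(2Z)-but-2-en-1-yl]-4,4,5,5-tetramethyl-1,3,2-dioxaborolane ((Z)-crotylboronic acid pinacol ester) | C/C=C\CB1OC(C)(C)C(C)(C)O1 | starting material
5 | 2-{[(1R,2S)-1-(2,5-dimethoxy-3-nitrophenyl)-2-methylbut-3-en-1-yl]oxy}-4,4,5,5-tetramethyl-1,3,2-dioxaborolane | COc1cc([N+](=O)[O-])c(OC)c(c1)[C@H](OB2OC(C)(C)C(C)(C)O2)[C@@H](C)C=C | intermediate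
6 | (1R,2S)-1-(2,5-dimethoxy-3-nitrophenyl)-2-methylbut-3-en-1-ol | COc1cc([N+](=O)[O-])c(OC)c(c1)[C@H](O)[C@@H](C)C=C | intermediate
7 | 2,5-dimethoxy-1-[(1R,2S)-1-methoxy-2-methylbut-3-en-1-yl]-3-nitrobenzene | COc1cc([N+](=O)[O-])c(OC)c(c1)[C@H](OC)[C@@H](C)C=C | intermediate
8 | carbon monoxide | [C-]#[O+] | starting material
9 | (4S,5R)-5-(2,5-dimethoxy-3-nitrophenyl)-5-methoxy-4-methylpentanal | COc1cc([N+](=O)[O-])c(OC)c(c1)[C@H](OC)[C@@H](C)CCC=O | intermediate
10 | (2,2,6,6-tetramethylpiperidin-1-yl)oxyl (TEMPO) | CC1(C)CCCC(C)(C)N1[O] | starting material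
11 | (2S,4S,5R)-5-(2,5-dimethoxy-3-nitrophenyl)-5-methoxy-4-methyl-2-[(2,2,6,6-tetramethylpiperidin-1-yl)oxy]pentanal | COc1cc([N+](=O)[O-])c(OC)c(c1)[C@H](OC)[C@@H](C)C[C@H](ON2C(C)(C)CCCC2(C)C)C=O | intermediate
12 | pinacol borate ester of 13 (O4–B) | COc1cc([N+](=O)[O-])c(OC)c(c1)[C@H](OC)[C@@H](C)C[C@H](ON2C(C)(C)CCCC2(C)C)[C@H](OB3OC(C)(C)C(C)(C)O3)[C@@H](C)C=C | intermediate
13 | (3S,4R,5S,7S,8R)-8-(2,5-dimethoxy-3-nitrophenyl)-8-methoxy-3,7-dimethyl-5-[(2,2,6,6-tetramethylpiperidin-1-yl)oxy]oct-1-en-4-ol | COc1cc([N+](=O)[O-])c(OC)c(c1)[C@H](OC)[C@@H](C)C[C@H](ON2C(C)(C)CCCC2(C)C)[C@H](O)[C@@H](C)C=C | intermediate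
14 | trimethyloxonium tetrafluoroborate | C[O+](C)C.F[B-](F)(F)F | starting material
15 | 1-{[(3S,4R,5S,7S,8R)-8-(2,5-dimethoxy-3-nitrophenyl)-4,8-dimethoxy-3,7-dimethyloct-1-en-5-yl]oxy}-2,2,6,6-tetramethylpiperidine | COc1cc([N+](=O)[O-])c(OC)c(c1)[C@H](OC)[C@@H](C)C[C@H](ON2C(C)(C)CCCC2(C)C)[C@H](OC)[C@@H](C)C=C | intermediate
16 | 2-methylprop-2-enal (methacrolein) | CC(=C)C=O | starting material
17 | (2E,4S,5R,6S,8S,9R)-9-(2,5-dimethoxy-3-nitrophenyl)-5,9-dimethoxy-2,4,8-trimethyl-6-[(2,2,6,6-tetramethylpiperidin-1-yl)oxy]non-2-enal | COc1cc([N+](=O)[O-])c(OC)c(c1)[C@H](OC)[C@@H](C)C[C@H](ON2C(C)(C)CCCC2(C)C)[C@H](OC)[C@@H](C)/C=C(\C)C=O | intermediate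
18 | but-3-yn-2-ol (one enantiomer; 18, 20 and 23 are drawn without their configuration throughout) | CC(O)C#C | starting material
19 | methanesulfonyl chloride | CS(Cl)(=O)=O | starting material
20 | but-3-yn-2-yl methanesulfonate | CC(OS(C)(=O)=O)C#C | intermediate
21 | tributyltin hydride | CCCC[SnH](CCCC)CCCC | starting material
22 | tributylstannyllithium | [Li][Sn](CCCC)(CCCC)CCCC | intermediate
23 | tributyl(buta-1,2-dien-1-yl)stannane | [H]C([Sn](CCCC)(CCCC)CCCC)=C=C([H])C | intermediate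
24 | (3S,4R,5E,7S,8R,9S,11S,12R)-12-(2,5-dimethoxy-3-nitrophenyl)-8,12-dimethoxy-3,5,7,11-tetramethyl-9-[(2,2,6,6-tetramethylpiperidin-1-yl)oxy]dodec-5-en-1-yn-4-ol | COc1cc([N+](=O)[O-])c(OC)c(c1)[C@H](OC)[C@@H](C)C[C@H](ON2C(C)(C)CCCC2(C)C)[C@H](OC)[C@@H](C)/C=C(\C)[C@H](O)[C@@H](C)C#C | intermediate
25 | trichloroacetyl isocyanate | ClC(Cl)(Cl)C(=O)N=C=O | starting material
26 | N-(trichloroacetyl)carbamate of 24 (at O4) | COc1cc([N+](=O)[O-])c(OC)c(c1)[C@H](OC)[C@@H](C)C[C@H](ON2C(C)(C)CCCC2(C)C)[C@H](OC)[C@@H](C)/C=C(\C)[C@H](OC(=O)NC(=O)C(Cl)(Cl)Cl)[C@@H](C)C#C | intermediate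
27 | (3S,4R,5E,7S,8R,9S,11S,12R)-12-(2,5-dimethoxy-3-nitrophenyl)-8,12-dimethoxy-3,5,7,11-tetramethyl-9-[(2,2,6,6-tetramethylpiperidin-1-yl)oxy]dodec-5-en-1-yn-4-yl carbamate | COc1cc([N+](=O)[O-])c(OC)c(c1)[C@H](OC)[C@@H](C)C[C@H](ON2C(C)(C)CCCC2(C)C)[C@H](OC)[C@@H](C)/C=C(\C)[C@H](OC(N)=O)[C@@H](C)C#C | intermediate
28 | 4,4,5,5-tetramethyl-1,3,2-dioxaborolane (pinacolborane) | CC1(C)OBOC1(C)C | starting material
29 | (1Z,3S,4R,5E,7S,8R,9S,11S,12R)-12-(2,5-dimethoxy-3-nitrophenyl)-8,12-dimethoxy-3,5,7,11-tetramethyl-1-(4,4,5,5-tetramethyl-1,3,2-dioxaborolan-2-yl)-9-[(2,2,6,6-tetramethylpiperidin-1-yl)oxy]dodeca-1,5-dien-4-yl carbamate | COc1cc([N+](=O)[O-])c(OC)c(c1)[C@H](OC)[C@@H](C)C[C@H](ON2C(C)(C)CCCC2(C)C)[C@H](OC)[C@@H](C)/C=C(\C)[C@H](OC(N)=O)[C@@H](C)/C=C\B3OC(C)(C)C(C)(C)O3 | intermediate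
30 | diethyl methylmalonate | CCOC(=O)C(C)C(=O)OCC | starting material
31 | triiodomethane (iodoform) | IC(I)I | starting material
32 | diethyl 2-(diiodomethyl)-2-methylpropanedioate | CCOC(=O)C(C)(C(I)I)C(=O)OCC | intermediate
33 | potassium hydroxide | [K+].[OH-] | starting material
34 | (2E)-3-iodo-2-methylprop-2-enoic acid | C/C(=C\I)C(=O)O | intermediate
35 | ethanethiol | CCS | starting material
36 | S-ethyl (2E)-3-iodo-2-methylprop-2-enethioate | C/C(=C\I)C(=O)SCC | intermediate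
37 | S-ethyl (2E,4Z,6S,7R,8E,10S,11R,12S,14S,15R)-7-(carbamoyloxy)-15-(2,5-dimethoxy-3-nitrophenyl)-11,15-dimethoxy-2,6,8,10,14-pentamethyl-12-[(2,2,6,6-tetramethylpiperidin-1-yl)oxy]pentadeca-2,4,8-trienethioate | COc1cc([N+](=O)[O-])c(OC)c(c1)[C@H](OC)[C@@H](C)C[C@H](ON2C(C)(C)CCCC2(C)C)[C@H](OC)[C@@H](C)/C=C(\C)[C@H](OC(N)=O)[C@@H](C)/C=C\C=C(/C)C(=O)SCC | intermediate
38 | S-ethyl (2E,4Z,6S,7R,8E,10S,11R,12S,14S,15R)-15-(3-amino-2,5-dimethoxyphenyl)-7-(carbamoyloxy)-12-hydroxy-11,15-dimethoxy-2,6,8,10,14-pentamethylpentadeca-2,4,8-trienethioate | COc1cc(N)c(OC)c(c1)[C@H](OC)[C@@H](C)C[C@H](O)[C@H](OC)[C@@H](C)/C=C(\C)[C@H](OC(N)=O)[C@@H](C)/C=C\C=C(/C)C(=O)SCC | intermediate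
39 | 3H-[1,2,3]triazolo[4,5-b]pyridin-3-yl ester (OAt ester) of the seco acid of 38, same stereodescriptors | COc1cc(N)c(OC)c(c1)[C@H](OC)[C@@H](C)C[C@H](O)[C@H](OC)[C@@H](C)/C=C(\C)[C@H](OC(N)=O)[C@@H](C)/C=C\C=C(/C)C(=O)On2nnc3cccnc32 | intermediate
40 | 19-membered macrolactam, 18,21-di-O-methyl ether of the target: (2E,4Z,8E; 6S,7R,10S,11R,12S,14S,15R) anilide N(C20)–C1 with 7-OCONH2, 12-OH and 11,15,18,21-OMe | CO[C@@H]1[C@@H](C)/C=C(\C)[C@H](OC(N)=O)[C@@H](C)/C=C\C=C(/C)C(=O)Nc2cc(OC)cc(c2OC)[C@H](OC)[C@@H](C)C[C@@H]1O | intermediate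
41 | water | O | starting material
42 | 18,21-para-quinone of the target (same macrolactam and stereodescriptors as 43) | CO[C@@H]1[C@@H](C)/C=C(\C)[C@H](OC(N)=O)[C@@H](C)/C=C\C=C(/C)C(=O)NC2=CC(=O)C=C(C2=O)[C@H](OC)[C@@H](C)C[C@@H]1O | intermediate
43 | CNP0548031.1: (2E,4Z,8E; 6S,7R,10S,11R,12S,14S,15R) 19-membered anilide with 7-OCONH2, 12-OH, 11,15-OMe and 18,21-hydroquinone | CO[C@@H]1[C@@H](C)/C=C(\C)[C@H](OC(N)=O)[C@@H](C)/C=C\C=C(/C)C(=O)Nc2cc(O)cc(c2O)[C@H](OC)[C@@H](C)C[C@@H]1O | target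

**Step count**

Total: 20 steps. Longest linear sequence: 15 steps (steps 1–8, 11–13, 17–20). The allenylstannane (steps 9–10) and the iodo thioester (steps 14–16) are side branches.

**Three steps most likely to fail, with fallbacks**

Step 19 (macrolactamisation). The aryl amine is flanked by an ortho methoxy group and is only moderately nucleophilic, so 13-membered lactonisation at the free 12-OH or oligomerisation may compete. The fallback sets out from 37 and comes back at 40. Fe powder and NH4Cl in EtOH/H2O (60 °C) reduce only the nitro group and leave the C12 O–N ether in place, giving the 12-O-(tetramethylpiperidinyl) amino thioester F1. LiOH in THF/H2O (0 °C) cleaves the thioester to the seco amino acid F2. Carboxyl activation with bis(2-oxo-3-oxazolidinyl)phosphinic chloride and iPr2NEt in toluene (0.001 M, 85 °C) closes the lactam with C12 still masked, giving the 12-O-(tetramethylpiperidinyl) macrolactam F3. Zn/AcOH (50 °C) then frees 12-OH to give 40.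

Step 13 (trans-hydroboration). Rhodium hydride side reactions, Z/E erosion or N–H borylation of the carbamate may lower the yield on this functionalised alkyne. The fallback sets out from 27 and comes back at 29. N-Iodosuccinimide with AgNO3 (10 mol%) in acetone gives the 1-iodoalkyne F4. Diimide, generated from 2-nitrobenzenesulfonohydrazide and Et3N in THF/iPrOH, reduces it to the (Z)-1-iodoalkene F5. Miyaura borylation (B2pin2, PdCl2(dppf), KOPh, toluene, 50 °C) with retention of geometry gives 29.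

Step 8 (cross-metathesis). The alkene in 15 carries an allylic methyl branch and two bulky neighbouring ethers, and methacrolein is a reluctant partner, so conversion may stall. The fallback sets out from 15 and comes back at 17. OsO4 (2 mol%), NaIO4 and 2,6-lutidine in dioxane/H2O cleave the vinyl group to the α-methyl aldehyde F6. Wittig olefination with 2-(triphenylphosphoranylidene)propanal (toluene, 80 °C) gives the E-enal 17.

**Further compounds**

F1 | step 19 | S-ethyl (2E,4Z,6S,7R,8E,10S,11R,12S,14S,15R)-15-(3-amino-2,5-dimethoxyphenyl)-7-(carbamoyloxy)-11,15-dimethoxy-2,6,8,10,14-pentamethyl-12-[(2,2,6,6-tetramethylpiperidin-1-yl)oxy]pentadeca-2,4,8-trienethioate | COc1cc(N)c(OC)c(c1)[C@H](OC)[C@@H](C)C[C@H](ON2C(C)(C)CCCC2(C)C)[C@H](OC)[C@@H](C)/C=C(\C)[C@H](OC(N)=O)[C@@H](C)/C=C\C=C(/C)C(=O)SCC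
F2 | step 19 | (2E,4Z,6S,7R,8E,10S,11R,12S,14S,15R)-15-(3-amino-2,5-dimethoxyphenyl)-7-(carbamoyloxy)-11,15-dimethoxy-2,6,8,10,14-pentamethyl-12-[(2,2,6,6-tetramethylpiperidin-1-yl)oxy]pentadeca-2,4,8-trienoic acid | COc1cc(N)c(OC)c(c1)[C@H](OC)[C@@H](C)C[C@H](ON2C(C)(C)CCCC2(C)C)[C@H](OC)[C@@H](C)/C=C(\C)[C@H](OC(N)=O)[C@@H](C)/C=C\C=C(/C)C(=O)O
F3 | step 19 | 12-O-(2,2,6,6-tetramethylpiperidin-1-yl) ether of macrolactam 40 | CO[C@@H]1[C@@H](C)/C=C(\C)[C@H](OC(N)=O)[C@@H](C)/C=C\C=C(/C)C(=O)Nc2cc(OC)cc(c2OC)[C@H](OC)[C@@H](C)C[C@@H]1ON3C(C)(C)CCCC3(C)C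
F4 | step 13 | (3S,4R,5E,7S,8R,9S,11S,12R)-12-(2,5-dimethoxy-3-nitrophenyl)-1-iodo-8,12-dimethoxy-3,5,7,11-tetramethyl-9-[(2,2,6,6-tetramethylpiperidin-1-yl)oxy]dodec-5-en-1-yn-4-yl carbamate | COc1cc([N+](=O)[O-])c(OC)c(c1)[C@H](OC)[C@@H](C)C[C@H](ON2C(C)(C)CCCC2(C)C)[C@H](OC)[C@@H](C)/C=C(\C)[C@H](OC(N)=O)[C@@H](C)C#CI
F5 | step 13 | (1Z,3S,4R,5E,7S,8R,9S,11S,12R)-12-(2,5-dimethoxy-3-nitrophenyl)-1-iodo-8,12-dimethoxy-3,5,7,11-tetramethyl-9-[(2,2,6,6-tetramethylpiperidin-1-yl)oxy]dodeca-1,5-dien-4-yl carbamate | COc1cc([N+](=O)[O-])c(OC)c(c1)[C@H](OC)[C@@H](C)C[C@H](ON2C(C)(C)CCCC2(C)C)[C@H](OC)[C@@H](C)/C=C(\C)[C@H](OC(N)=O)[C@@H](C)/C=C\I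
F6 | step 8 | (2R,3R,4S,6S,7R)-7-(2,5-dimethoxy-3-nitrophenyl)-3,7-dimethoxy-2,6-dimethyl-4-[(2,2,6,6-tetramethylpiperidin-1-yl)oxy]heptanal | COc1cc([N+](=O)[O-])c(OC)c(c1)[C@H](OC)[C@@H](C)C[C@H](ON2C(C)(C)CCCC2(C)C)[C@H](OC)[C@@H](C)C=O
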